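**Retrosynthetic overview**
The C3=C4 alkene of the 2H-chromene (arene = ring A, pyran = ring B, 4-hydroxyphenyl = ring C) is traced back to a chroman-4-one by reduction and dehydration; the ring C phenol travels as its MOM ether.
Ring B is cut across C3–C4 and O1–C8a: a three-atom dinucleophile O1–C2(CH3)2–C3 (the dilithio reagent from 1-chloro-2-methylpropan-2-ol) meets a benzonitrile whose nitrile carbon (C4, on C4a) stands ortho to a fluoride on C8a, an anionic [3+3] annulation.
The enabling feature: C4a of ring A carries C4 and is flanked by the two oxygen-bearing carbons C8a and C5, so a 2,6-difluorobenzonitrile is a ready 1,3-dielectrophile (C4, C8a) and its second fluoride brings in the C5 oxygen.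
That C5 oxygen enters by SNAr as a 2-methylbut-3-en-2-yl ether, which an aromatic Claisen rearrangement later turns into the C5 hydroxyl plus the C6 prenyl group.
The C7 side chain comes from B-alkyl Suzuki coupling of 4-bromo-2,6-difluorobenzonitrile with hydroborated 4-(methoxymethoxy)styrene; rings A and C are bought, and ring B is the only ring formed (step 4).

Key step: step 4

Assumption: the four starting materials and all reagents are taken as commercial; atom numbers are those of 2H-chromene (O1, C2, C3, C4, C4a, C5 to C8, C8a); the target has no stereocenter and no E/Z element.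

Step 1
Reactants: 1 4-(methoxymethoxy)benzaldehyde
Product: 2 1-ethenyl-4-(methoxymethoxy)benzene
Conditions: Ph3PCH3Br, KOtBu, THF, 0 °C → rt
Reagents that add atoms: methyltriphenylphosphonium bromide, C[P+](c1ccccc1)(c1ccccc1)c1ccccc1.[Br-]
Why: Wittig methylenation of an aryl aldehyde by the non-stabilised ylide is reliable, and the MOM acetal is inert to KOtBu.

Step 2
Reactants: 2 1-ethenyl-4-(methoxymethoxy)benzene; 3 4-bromo-2,6-difluorobenzonitrile
Product: 5 2,6-difluoro-4-{2-[4-(methoxymethoxy)phenyl]ethyl}benzonitrile, via B-alkyl-9-BBN adduct 4 (not isolated)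
Conditions: 9-BBN, THF, 0 °C → rt; then 3, Pd(dppf)Cl2 (cat.), K3PO4, DMF/H2O, rt
Reagents that add atoms: none
Why: Anti-Markovnikov hydroboration of the styrene followed by B-alkyl Suzuki–Miyaura coupling should join the sp3 carbon to the arene, because the C–Br bond para to the nitrile undergoes oxidative addition while the C–F bonds and the nitrile stay untouched at room temperature.

Step 3
Reactants: 5 2,6-difluoro-4-{2-[4-(methoxymethoxy)phenyl]ethyl}benzonitrile; 6 2-methylbut-3-en-2-ol
Product: 7 2-fluoro-4-{2-[4-(methoxymethoxy)phenyl]ethyl}-6-[(2-methylbut-3-en-2-yl)oxy]benzonitrile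
Conditions: NaH, THF, 0 °C → rt
Reagents that add atoms: none
Why: Nucleophilic aromatic substitution (SNAr) of one of the two equivalent fluorides ortho to the nitrile by the tertiary alkoxide should stop after one substitution, because the new alkoxy group deactivates the ring towards a second attack.

Step 4
Reactants: 7 2-fluoro-4-{2-[4-(methoxymethoxy)phenyl]ethyl}-6-[(2-methylbut-3-en-2-yl)oxy]benzonitrile; 8 1-chloro-2-methylpropan-2-ol
Product: 12 7-{2-[4-(methoxymethoxy)phenyl]ethyl}-2,2-dimethyl-5-[(2-methylbut-3-en-2-yl)oxy]-2,3-dihydro-4H-chromen-4-one, via dilithio reagent 9 (not isolated), via lithium ketimide 10 (not isolated), via cyclic imine 11 (not isolated)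
Conditions: 8, n-BuLi, THF, −78 °C; LiC10H8 (2 equiv), −78 °C; then 7, −78 °C; t-BuOH (1 equiv), DMPU, −78 → 50 °C; aq AcOH, rt
Reagents that add atoms: water, O
Why: Reductive lithiation turns the electrophilic chloromethyl carbon of 8 into the carbanion of 9 (polarity reversal), which adds to the nitrile carbon of 7 to make the C3–C4 bond (ketimide 10); after protonation at nitrogen by t-BuOH the tertiary lithium alkoxide attacks the fluorine-bearing ring carbon ortho to the C=N group and expels fluoride (SNAr) to make the O1–C8a bond (imine 11), and aqueous acetic acid hydrolyses the imine to ketone 12. The closest known reaction types are the addition of β-oxido alkyllithium reagents made from chlorohydrins to carbon electrophiles, the addition of organolithiums to aryl nitriles, and the base-mediated SNAr closure of 1-(2-fluoroaryl)-3-hydroxy ketones to chroman-4-ones, run here as one anionic [3+3] annulation. Ring B closes in the 6-exo mode by addition–elimination at the arene carbon. No stereocenter is formed. The step needs attack of the carbanion on the nitrile rather than on the C–F carbon, which the low temperature and the high electrophilicity of the nitrile should secure, and closure at the C–F carbon rather than at the ether-bearing ortho carbon, which is secured because fluoride is by far the better nucleofuge in SNAr. Reagent 9 is kept at −78 °C until it is consumed so that β-elimination to isobutene does not compete.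

Step 5
Reactants: 12 7-{2-[4-(methoxymethoxy)phenyl]ethyl}-2,2-dimethyl-5-[(2-methylbut-3-en-2-yl)oxy]-2,3-dihydro-4H-chromen-4-one
Product: 14 5-hydroxy-7-{2-[4-(methoxymethoxy)phenyl]ethyl}-2,2-dimethyl-6-(3-methylbut-2-en-1-yl)-2,3-dihydro-4H-chromen-4-one, via ortho-dienone 13 (not isolated)
Conditions: PhNEt2, 130 °C
Reagents that add atoms: none
Why: The aromatic Claisen rearrangement ([3,3]-sigmatropic shift) of the 1,1-dimethylallyl aryl ether should deliver the allyl unit with transposition to C6, the only ortho position that carries hydrogen, and tautomerisation of the transient racemic dienone 13 gives the phenol held by a hydrogen bond to the C4 ketone.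

Step 6
Reactants: 14 5-hydroxy-7-{2-[4-(methoxymethoxy)phenyl]ethyl}-2,2-dimethyl-6-(3-methylbut-2-en-1-yl)-2,3-dihydro-4H-chromen-4-one
Product: 15 5-hydroxy-7-[2-(4-hydroxyphenyl)ethyl]-2,2-dimethyl-6-(3-methylbut-2-en-1-yl)-2,3-dihydro-4H-chromen-4-one
Conditions: HCl (aq), MeOH, 40 °C
Reagents that add atoms: none
Why: Acid-catalysed methanolysis of the MOM acetal should free the ring C phenol at the robust chromanone stage, where the C5 hydroxyl is tied up in a hydrogen bond to the ketone and is therefore slow to cyclise onto the prenyl group.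

Step 7
Reactants: 15 5-hydroxy-7-[2-(4-hydroxyphenyl)ethyl]-2,2-dimethyl-6-(3-methylbut-2-en-1-yl)-2,3-dihydro-4H-chromen-4-one
Product: 17 7-[2-(4-hydroxyphenyl)ethyl]-2,2-dimethyl-6-(3-methylbut-2-en-1-yl)-2H-chromen-5-ol (the target), via chroman-4-ol 16 (not isolated)
Conditions: NaBH4, THF/MeOH, 0 °C; then p-TsOH·H2O (cat.), THF, rt
Reagents that add atoms: none
Why: Hydride reduction of the aryl ketone followed by acid-catalysed dehydration of the benzylic alcohol (through the cation stabilised by the C5 oxygen) should install the C3=C4 double bond, the only possible elimination because C3 carries the sole β-hydrogens, and the racemic C4 stereocenter of 16 is destroyed again.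

**Compound list**
1 | 4-(methoxymethoxy)benzaldehyde | COCOc1ccc(C=O)cc1 | starting material
2 | 1-ethenyl-4-(methoxymethoxy)benzene | C=Cc1ccc(OCOC)cc1 | intermediate
3 | 4-bromo-2,6-difluorobenzonitrile | N#Cc1c(F)cc(Br)cc1F | starting material
4 | 9-{2-[4-(methoxymethoxy)phenyl]ethyl}-9-borabicyclo[3.3.1]nonane | COCOc1ccc(CCB2C3CCCC2CCC3)cc1 | intermediate
5 | 2,6-difluoro-4-{2-[4-(methoxymethoxy)phenyl]ethyl}benzonitrile | COCOc1ccc(CCc2cc(F)c(C#N)c(F)c2)cc1 | intermediate
6 | 2-methylbut-3-en-2-ol | CC(C)(O)C=C | starting material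
7 | 2-fluoro-4-{2-[4-(methoxymethoxy)phenyl]ethyl}-6-[(2-methylbut-3-en-2-yl)oxy]benzonitrile | COCOc1ccc(CCc2cc(F)c(C#N)c(OC(C)(C)C=C)c2)cc1 | intermediate
8 | 1-chloro-2-methylpropan-2-ol | CC(C)(O)CCl | starting material
9 | lithium 1-lithio-2-methylpropan-2-olate, LiCH2C(CH3)2OLi | [Li]CC(C)(C)O[Li] | intermediate
10 | N-lithio ketimine lithium alkoxide formed by addition of 9 to the nitrile of 7 | COCOc1ccc(CCc2cc(F)c(C(=N[Li])CC(C)(C)O[Li])c(OC(C)(C)C=C)c2)cc1 | intermediate
11 | 7-{2-[4-(methoxymethoxy)phenyl]ethyl}-2,2-dimethyl-5-[(2-methylbut-3-en-2-yl)oxy]-2,3-dihydro-4H-chromen-4-imine | COCOc1ccc(CCc2cc3c(c(OC(C)(C)C=C)c2)C(=N)CC(C)(C)O3)cc1 | intermediate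
12 | 7-{2-[4-(methoxymethoxy)phenyl]ethyl}-2,2-dimethyl-5-[(2-methylbut-3-en-2-yl)oxy]-2,3-dihydro-4H-chromen-4-one | COCOc1ccc(CCc2cc3c(c(OC(C)(C)C=C)c2)C(=O)CC(C)(C)O3)cc1 | intermediate
13 | 7-{2-[4-(methoxymethoxy)phenyl]ethyl}-2,2-dimethyl-6-(3-methylbut-2-en-1-yl)-2,3-dihydro-4H-chromene-4,5(6H)-dione (ortho-dienone, racemic at C6) | COCOc1ccc(CCC2=CC3=C(C(=O)CC(C)(C)O3)C(=O)C2CC=C(C)C)cc1 | intermediate
14 | 5-hydroxy-7-{2-[4-(methoxymethoxy)phenyl]ethyl}-2,2-dimethyl-6-(3-methylbut-2-en-1-yl)-2,3-dihydro-4H-chromen-4-one | COCOc1ccc(CCc2cc3OC(C)(C)CC(=O)c3c(O)c2CC=C(C)C)cc1 | intermediate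
15 | 5-hydroxy-7-[2-(4-hydroxyphenyl)ethyl]-2,2-dimethyl-6-(3-methylbut-2-en-1-yl)-2,3-dihydro-4H-chromen-4-one | Oc1ccc(CCc2cc3OC(C)(C)CC(=O)c3c(O)c2CC=C(C)C)cc1 | intermediate
16 | 7-[2-(4-hydroxyphenyl)ethyl]-2,2-dimethyl-6-(3-methylbut-2-en-1-yl)-3,4-dihydro-2H-chromene-4,5-diol (racemic at C4) | Oc1ccc(CCc2cc3OC(C)(C)CC(O)c3c(O)c2CC=C(C)C)cc1 | intermediate
17 | 7-[2-(4-hydroxyphenyl)ethyl]-2,2-dimethyl-6-(3-methylbut-2-en-1-yl)-2H-chromen-5-ol | CC(C)=CCc1c(CCc2ccc(O)cc2)cc2c(c1O)C=CC(C)(C)O2 | target

**Step count and risks**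
Total step count: 7. Longest linear sequence: 7 steps (1 → 2 → 5 → 7 → 12 → 14 → 15 → 17).

The three steps most likely to fail:

Step 4. What may go wrong is β-elimination of the dilithio reagent before it adds, displacement of fluoride by the carbanion instead of addition to the nitrile, or stalling of the ring closure at the ketimine stage with reversal of the addition (cleavage to acetone). The fallback builds the same ring stepwise from a methyl ketone by known chemistry and sets out from 7. MeLi (THF, −78 → 0 °C, then aq AcOH) should add to the nitrile and give, after hydrolysis, the aryl methyl ketone F1. Its kinetic lithium enolate (LiN(iPr)2, THF, −78 °C) should add to acetone to give the aldol adduct F2. NaH in THF at 0 °C should then close ring B by SNAr of the tertiary alkoxide on the fluoride ortho to the ketone, which brings the route back at 12.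

Step 5. What may go wrong is ionisation of the tertiary allyl aryl ether with loss of isoprene instead of the [3,3] shift, or migration through C4a on to C8. The fallback replaces the pericyclic step by a cationic 1,3-shift and sets out from 12. Pd(PPh3)4 (zerovalent palladium) with morpholine in THF should remove the 2-methylbut-3-en-2-yl group and give the C5 phenol F3. Prenyl bromide with K2CO3 in acetone should give the prenyl ether F4. Stirring F4 over MgSiO3 (Florisil) in toluene should move the prenyl group from oxygen to the ortho carbon C6 without allylic inversion, which brings the route back at 14.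

Step 7. What may go wrong is over-reduction of the ortho-hydroxybenzylic alcohol through its quinone methide, or acid-induced cyclisation of the C5 hydroxyl onto the prenyl double bond during the dehydration. The fallback makes the alkene by a Shapiro reaction before deprotection, so that neither hydride nor acid is present at the alkene-forming stage, and sets out from 14. TsNHNH2 (EtOH, cat. AcOH, reflux) should give the tosylhydrazone F5. MeLi (excess, THF, 0 °C → rt, then water) should give by Shapiro elimination the MOM-protected chromene F6. HCl in MeOH at room temperature should then remove the MOM group, which brings the route back at 17.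

Further compounds
F1 | step 4 | 1-(2-fluoro-4-{2-[4-(methoxymethoxy)phenyl]ethyl}-6-[(2-methylbut-3-en-2-yl)oxy]phenyl)ethan-1-one | COCOc1ccc(CCc2cc(F)c(C(C)=O)c(OC(C)(C)C=C)c2)cc1
F2 | step 4 | 1-(2-fluoro-4-{2-[4-(methoxymethoxy)phenyl]ethyl}-6-[(2-methylbut-3-en-2-yl)oxy]phenyl)-3-hydroxy-3-methylbutan-1-one | COCOc1ccc(CCc2cc(F)c(C(=O)CC(C)(C)O)c(OC(C)(C)C=C)c2)cc1
F3 | step 5 | 5-hydroxy-7-{2-[4-(methoxymethoxy)phenyl]ethyl}-2,2-dimethyl-2,3-dihydro-4H-chromen-4-one | COCOc1ccc(CCc2cc3OC(C)(C)CC(=O)c3c(O)c2)cc1
F4 | step 5 | 7-{2-[4-(methoxymethoxy)phenyl]ethyl}-2,2-dimethyl-5-[(3-methylbut-2-en-1-yl)oxy]-2,3-dihydro-4H-chromen-4-one | COCOc1ccc(CCc2cc3OC(C)(C)CC(=O)c3c(OCC=C(C)C)c2)cc1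
F5 | step 7 | N'-[5-hydroxy-7-{2-[4-(methoxymethoxy)phenyl]ethyl}-2,2-dimethyl-6-(3-methylbut-2-en-1-yl)-2,3-dihydro-4H-chromen-4-ylidene]-4-methylbenzenesulfonohydrazide | COCOc1ccc(CCc2cc3OC(C)(C)CC(=NNS(=O)(=O)c4ccc(C)cc4)c3c(O)c2CC=C(C)C)cc1
F6 | step 7 | 7-{2-[4-(methoxymethoxy)phenyl]ethyl}-2,2-dimethyl-6-(3-methylbut-2-en-1-yl)-2H-chromen-5-ol | COCOc1ccc(CCc2cc3OC(C)(C)C=Cc3c(O)c2CC=C(C)C)cc1
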